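**Reckoning unit.** The molar-minute of incoming ligand, its charged concentration c times the time t, is the unit I reckon in, and Sunday's run, Thursday's run and the flask start with the same 0.80 M of starting complex.

| flask | starting complex | incoming ligand | remark | time |
|---|---|---|---|---|
| Sunday's | 0.80 M | 0.40 M | run made earlier |  |
| Thursday's | 0.80 M | 1.6 M | run made earlier |  |
| flask | 0.80 M | 0.800 M |  | 2.0 h |

| run | time / min | complex with one exchanged / % |
|---|---|---|
| Sunday's | 6.00 | 0.8 |
| Sunday's | 10.0 | 0.5 |
| Sunday's | 15.0 | 1.5 |
| Sunday's | 25.0 | 2.1 |
| Sunday's | 40.0 | 3.2 |
| Sunday's | 80.0 | 5.8 |
| Thursday's | 5.00 | 2.0 |
| Thursday's | 15.0 | 4.5 |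
| Thursday's | 25.0 | 6.7 |
| Thursday's | 40.0 | 9.1 |
| Thursday's | 60.0 | 11.7 |
| Thursday's | 80.0 | 13.3 |

(scatter of a reading: 0.3 percentage points)

- equivalents of incoming ligand to starting complex, everything else as given, that leave most complex with one exchanged at 2.0 h
- the amount of complex with one exchanged then, in percent of the starting complex charged
- the amount of complex with one exchanged with the amounts as given

- a species is counted by the starting complex in it: one idle adduct B counts as two
- amounts and yields of complex with one exchanged count idle adduct B too
- amounts and yields of leaving ligand count idle adduct A too
- the numbers in the tables scatter with a standard deviation of 0.3 percentage points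
- steps under discussion: starting complex + incoming ligand <-> leaving ligand + complex with one exchanged; complex with one exchanged + incoming ligand <-> leaving ligand + complex with two exchanged; complex with two exchanged + incoming ligand <-> leaving ligand + complex with three exchanged; complex with three exchanged + incoming ligand <-> leaving ligand + complex with four exchanged; leaving ligand + incoming ligand <-> idle adduct A; starting complex + complex with one exchanged <-> idle adduct B
- in an amount of complex with one exchanged, one idle adduct B counts as one complex with one exchanged

**Main step.** Complex with one exchanged is the intermediate of a consecutive series, and Sunday's last reading gives a gain per molar-minute g = 0.00181 /M/min, as a fraction of the starting complex charged. Counting this step by itself, the flask's 96.0 M·min would give 17.4%.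

**Second exchange.** This step takes away the intermediate, so the comparison of loss with gain drifts as the intermediate builds. Between Thursday's last two readings the net gain is 5.00 × 10⁻⁴ /M/min, a quarter of g. Thursday's reading at 60.0 min has the flask's ct and stands at 11.7%, so the bend, which these readings don't divide among the second exchange, the spent ligand and the adducts, costs 5.7 percentage points against my count.

**Spent ligand.** The flask has half Thursday's charge, so equal conversion spends a larger share of it. I reckon the share taken by the first exchange as s = g·c(starting complex)·t, which is 17.4% in the flask, and I define the effective exposure E as ct times one minus half of s. The flask's E is 87.6 M·min. Thursday's E is 62.1 M·min at 40.0 min and 91.8 M·min at 60.0 min, and reading between them I commit to 11.3%. Thursday's run still climbs at its last reading, at a ct of 128 M·min, so I set no number on the peak.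

**The forecast.** It gives 11.3% for the flask and a peak of 15.5% at 2.7 equiv. It works from a rate ratio where I read Thursday's curve: “The simplest reading is that the second exchange is faster”.

**Flask result.** The flask holds 11.3%, and the best charge, 2.57 equiv, gives 15.0%.

    starting complex + incoming ligand ⇌ leaving ligand + complex with one exchanged (K = 3.70, k = 0.130 /M/h)
    complex with one exchanged + incoming ligand ⇌ leaving ligand + complex with two exchanged (K = 9.00, k = 0.700 /M/h)
    complex with two exchanged + incoming ligand ⇌ leaving ligand + complex with three exchanged (K = 12.0, k = 0.260 /M/h)
    complex with three exchanged + incoming ligand ⇌ leaving ligand + complex with four exchanged (K = 5.60, k = 0.0680 /M/h)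
    leaving ligand + incoming ligand ⇌ idle adduct A, settled at all times (K = 2.00 /M)
    starting complex + complex with one exchanged ⇌ idle adduct B, settled at all times (K = 0.550 /M)

**Neighbour flask.** The neighbour flask, charged with 0.32 M of incoming ligand, runs the same 2.0 h, so my reckoned s stays 17.4% and E is 35.1 M·min against the flask's 87.6 M·min. Thursday's E is 23.7 M·min at 15.0 min and 39.3 M·min at 25.0 min, and reading between them gives 6.10%, while the neighbour flask holds 6.00%.

The numbers in the tables were generated by integration from invented constants, and the scatter is random.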